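## Retrosynthetic overview

1. Target 22 comes from enone triol 19 by late angeloylation of the C3 hydroxyl (eudesmane numbering: ring A = C1–C5, C10; ring B = C5–C10). The C8 ketone is carried as a carbinol and revealed last by allylic oxidation.
2. Key disconnection: ring B is opened at C7–C8 and closed by an intramolecular Nozaki–Hiyama–Kishi addition of a (Z)-alkenyl iodide (C7) to an aldehyde (C8).
3. Enabling feature: the tertiary hydroxyl on C11, the carbon attached to C7 of ring B. As a propargylic alcohol it directs a trans-hydrostannation that puts the metal on C7 and hydrogen on C6, so the C7–metal bond lies cis to C5 and can reach C8.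
4. Ring A is made first by an enantioselective Diels–Alder reaction of an (E)-2-methylenynal (C5–C7, C9–C14) with a 2-siloxydiene (C1–C4, C15), which fixes C5/C10. Its silyl enol ether is converted into a 1-en-3-one so that C4 is the only enolisable site for the later hydroxylation.
5. Order of ring formation: ring A (step 4), then ring B (step 9). C4–OH, C1–C2 saturation and C3–OH are then set on the rigid trans-decalin.

Key step: step 9

Remark: the methyl-bearing carbon next to the ring A carbonyl (C4) is carried as an epimer mixture in 8–14, and C8 as an epimer mixture in 14–18. Both are left open in the SMILES and converge later (steps 10 and 13).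

Assumption: the sense of induction of the oxazaborolidinium catalyst in step 4 must be confirmed on the first adduct; if 8 forms as its enantiomer, the (S)-configured catalyst is used instead.

## Route

Step 1
Reactants: 1 2-methyl-2-[(trimethylsilyl)oxy]but-3-yne
Product: 3 4-methyl-4-[(trimethylsilyl)oxy]pent-2-ynal, via lithium acetylide 2 (not isolated)
Conditions: n-BuLi, THF, −78 °C; DMF, −78 → 0 °C; inverse quench into cold aq. KH2PO4/MTBE
Reagents that add atoms: N,N-dimethylformamide CN(C)C=O; n-butyllithium [Li]CCCC (lithium of 2 only)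
Why: Formylation of a lithium acetylide with DMF should give the ynal, and the buffered inverse quench releases the aldehyde without cleaving the tertiary silyl ether.

Step 2
Reactants: 3 4-methyl-4-[(trimethylsilyl)oxy]pent-2-ynal; 4 2-(triphenyl-λ5-phosphanylidene)propanal
Product: 5 (2E)-2,6-dimethyl-6-[(trimethylsilyl)oxy]hept-2-en-4-ynal
Conditions: CH2Cl2, 0 °C → rt
Reagents that add atoms: none
Why: Wittig olefination with the stabilised 2-formyl ylide is E-selective and should stop at the mono-olefin, because the ynal is far more electrophilic than the α-branched enal that forms.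

Step 3
Reactants: 6 pent-1-en-3-one
Product: 7 (3Z)-3-{[tri(propan-2-yl)silyl]oxy}penta-1,3-diene
Conditions: i-Pr3SiOTf, Et3N, CH2Cl2, 0 °C → rt
Reagents that add atoms: triisopropylsilyl trifluoromethanesulfonate CC(C)[Si](C(C)C)(C(C)C)OS(=O)(=O)C(F)(F)F
Why: Silyl enol ether formation by soft enolisation of the ethyl ketone should give mainly the (Z)-enol ether, the 2-siloxydiene whose methyl group lies outside the s-cis diene.

Step 4
Reactants: 5 (2E)-2,6-dimethyl-6-[(trimethylsilyl)oxy]hept-2-en-4-ynal; 7 (3Z)-3-{[tri(propan-2-yl)silyl]oxy}penta-1,3-diene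
Product: 8 (1S,6R)-1,5-dimethyl-6-{3-methyl-3-[(trimethylsilyl)oxy]but-1-yn-1-yl}-4-{[tri(propan-2-yl)silyl]oxy}cyclohex-3-ene-1-carbaldehyde (C5 epimers)
Conditions: 7 (2 equiv), oxazaborolidinium triflimide (20 mol %) from (R)-3,3-diphenyl-1-(2-methylphenyl)tetrahydro-1H,3H-pyrrolo[1,2-c][1,3,2]oxazaborole and HNTf2, CH2Cl2, −78 → −40 °C
Reagents that add atoms: none
Why: In this catalytic enantioselective Diels–Alder reaction the 2-siloxy group directs the methyl-bearing diene terminus to the β-carbon of the enal (C4–C5 and C1–C10 bonds), the E geometry of the dienophile is transferred suprafacially so that alkynyl and quaternary methyl end up cis (C5/C10), and the formyl-bound chiral Lewis acid shields one face so that the diene adds to the C2-Si/C3-Re face of 5.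

Step 5
Reactants: 8 (1S,6R)-1,5-dimethyl-6-{3-methyl-3-[(trimethylsilyl)oxy]but-1-yn-1-yl}-4-{[tri(propan-2-yl)silyl]oxy}cyclohex-3-ene-1-carbaldehyde
Product: 9 (1S,6R)-1,5-dimethyl-6-{3-methyl-3-[(trimethylsilyl)oxy]but-1-yn-1-yl}-4-oxocyclohex-2-ene-1-carbaldehyde (C5 epimers)
Conditions: Pd(OAc)2 (1.1 equiv), MeCN, 40 °C
Reagents that add atoms: none
Why: Saegusa–Ito oxidation of the regiodefined silyl enol ether (C2-bound palladium enolate, β-hydride elimination from C1) should give the 1-en-3-one, which leaves C4 as the only enolisable position next to the C3 carbonyl.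

Step 6
Reactants: 9 (1S,6R)-1,5-dimethyl-6-{3-methyl-3-[(trimethylsilyl)oxy]but-1-yn-1-yl}-4-oxocyclohex-2-ene-1-carbaldehyde
Product: 10 (4S,5S)-4-(2-methoxyethenyl)-4,6-dimethyl-5-{3-methyl-3-[(trimethylsilyl)oxy]but-1-yn-1-yl}cyclohex-2-en-1-one (E/Z mixture)
Conditions: MeOCH2PPh3Cl, KN(SiMe3)2, THF, 0 °C; then 9, −78 → −20 °C
Reagents that add atoms: (methoxymethyl)triphenylphosphonium chloride COC[P+](c1ccccc1)(c1ccccc1)c1ccccc1.[Cl-]
Why: Wittig methoxymethylenation adds C8; the non-stabilised ylide should react with the aldehyde much faster than with the conjugated ring ketone at low temperature.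

Step 7
Reactants: 10 (4S,5S)-4-(2-methoxyethenyl)-4,6-dimethyl-5-{3-methyl-3-[(trimethylsilyl)oxy]but-1-yn-1-yl}cyclohex-2-en-1-one
Product: 11 2-[(1S,6S)-6-(3-hydroxy-3-methylbut-1-yn-1-yl)-1,5-dimethyl-4-oxocyclohex-2-en-1-yl]acetaldehyde
Conditions: 2 M aq. HCl, THF, 0 °C → rt
Reagents that add atoms: water O
Why: Acid-catalysed enol ether hydrolysis should unmask the C8 aldehyde and at the same time cleave the tertiary trimethylsilyl ether, whose hydroxyl is needed free in step 8.

Step 8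
Reactants: 11 2-[(1S,6S)-6-(3-hydroxy-3-methylbut-1-yn-1-yl)-1,5-dimethyl-4-oxocyclohex-2-en-1-yl]acetaldehyde
Product: 13 2-{(1S,6R)-6-[(1Z)-3-hydroxy-2-iodo-3-methylbut-1-en-1-yl]-1,5-dimethyl-4-oxocyclohex-2-en-1-yl}acetaldehyde, via alkenylstannane 12 (not isolated)
Conditions: [(C5Me5)RuCl]4 (2 mol %), Bu3SnH (1.1 equiv, slow addition), CH2Cl2, rt; then I2, 0 °C; aq. Na2S2O3/KF work-up
Reagents that add atoms: tributylstannane CCCC[SnH](CCCC)CCCC (tin of 12 only); iodine II
Why: In the ruthenium-catalysed trans-hydrostannation, hydrogen bonding of the propargylic C11–OH to the chloride ligand should deliver tin to the proximal carbon C7 and hydrogen to C6 from the opposite side, and iododestannation with retention then gives the (Z)-alkenyl iodide with iodine cis to C5.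

Step 9
Reactants: 13 2-{(1S,6R)-6-[(1Z)-3-hydroxy-2-iodo-3-methylbut-1-en-1-yl]-1,5-dimethyl-4-oxocyclohex-2-en-1-yl}acetaldehyde
Product: 14 (4aS,8aS)-6-hydroxy-7-(2-hydroxypropan-2-yl)-1,4a-dimethyl-4a,5,6,8a-tetrahydronaphthalen-2(1H)-one (C1 and C6 epimers)
Conditions: CrCl2 (6 equiv), NiCl2 (0.1 equiv), DMSO (0.01 M), rt; aq. work-up
Reagents that add atoms: none
Why: Oxidative addition of the C7–I bond to zerovalent nickel (formed from NiCl2 by CrCl2), transmetalation to trivalent chromium and addition of the alkenylchromium to the C8 aldehyde should form the C7–C8 bond, an intramolecular Nozaki–Hiyama–Kishi reaction. Ring B closes in a 6-exo-trig mode (C7 attacks the exocyclic C8=O), which is possible only because the alkenyl metal is held cis to C5, a geometry fixed by the hydroxyl-directed trans-hydrostannation of step 8 and retained through iodination and transmetalation. The trans ring fusion follows from the trans arrangement of the C5 and C10 side chains set in step 4. The new carbinol centre C8 is not controlled and need not be, since both epimers are oxidised to the same ketone in step 13. The step needs chemoselectivity for the aldehyde over the ring A enone and tolerance of the free tertiary hydroxyl, both typical of organochromium reagents, and high dilution should suppress intermolecular coupling.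

Step 10
Reactants: 14 (4aS,8aS)-6-hydroxy-7-(2-hydroxypropan-2-yl)-1,4a-dimethyl-4a,5,6,8a-tetrahydronaphthalen-2(1H)-one
Product: 16 (1S,4aS,8aR)-1,6-dihydroxy-7-(2-hydroxypropan-2-yl)-1,4a-dimethyl-4a,5,6,8a-tetrahydronaphthalen-2(1H)-one (C6 epimers), via tripotassium dienolate 15 (not isolated)
Conditions: KN(SiMe3)2 (3.3 equiv), THF, −78 °C; then 3-phenyl-2-(phenylsulfonyl)oxaziridine, −78 °C; aq. NH4Cl
Reagents that add atoms: 3-phenyl-2-(phenylsulfonyl)oxaziridine O=S(=O)(c1ccccc1)N1OC1c1ccccc1; potassium bis(trimethylsilyl)amide C[Si](C)(C)[N-][Si](C)(C)C.[K+] (potassium of 15 only)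
Why: Electrophilic hydroxylation of a ketone enolate with an N-sulfonyloxaziridine: the cross-conjugated dienolate can form only at C4, and the oxidant should approach from the α-face, anti to the axial angular methyl at C10, setting the 4α-hydroxy-4β-methyl centre.

Step 11
Reactants: 16 (1S,4aS,8aR)-1,6-dihydroxy-7-(2-hydroxypropan-2-yl)-1,4a-dimethyl-4a,5,6,8a-tetrahydronaphthalen-2(1H)-one
Product: 17 (1S,4aR,8aR)-1,6-dihydroxy-7-(2-hydroxypropan-2-yl)-1,4a-dimethyl-3,4,4a,5,6,8a-hexahydronaphthalen-2(1H)-one (C6 epimers)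
Conditions: H2 (1 atm), RhCl(PPh3)3 (10 mol %), benzene–EtOH, rt
Reagents that add atoms: none
Why: Homogeneous hydrogenation with RhCl(PPh3)3 should reduce the unhindered disubstituted C1=C2 bond of the enone and leave the hindered trisubstituted C6=C7 bond, as is known for 1,4-dien-3-ones with an angular methyl group.

Step 12
Reactants: 17 (1S,4aR,8aR)-1,6-dihydroxy-7-(2-hydroxypropan-2-yl)-1,4a-dimethyl-3,4,4a,5,6,8a-hexahydronaphthalen-2(1H)-one
Product: 18 (1S,2S,4aR,8aR)-7-(2-hydroxypropan-2-yl)-1,4a-dimethyl-1,2,3,4,4a,5,6,8a-octahydronaphthalene-1,2,6-triol (C6 epimers)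
Conditions: NaBH4, MeOH, −20 → 0 °C
Reagents that add atoms: none
Why: Borohydride reduction of the cyclohexanone by axial attack from the α-face, anti to the axial methyl groups at C4 and C10, should give the equatorial 3β-alcohol trans to the C4 hydroxyl.

Step 13
Reactants: 18 (1S,2S,4aR,8aR)-7-(2-hydroxypropan-2-yl)-1,4a-dimethyl-1,2,3,4,4a,5,6,8a-octahydronaphthalene-1,2,6-triol
Product: 19 (4aR,5S,6S,8aR)-5,6-dihydroxy-3-(2-hydroxypropan-2-yl)-5,8a-dimethyl-4a,5,6,7,8,8a-hexahydronaphthalen-2(1H)-one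
Conditions: MnO2 (activated, excess), CH2Cl2, rt
Reagents that add atoms: none
Why: Manganese dioxide oxidation is selective for the allylic secondary alcohol at C8 and should leave the saturated C3 carbinol and the tertiary alcohols untouched, revealing the ring B enone from both C8 epimers.

Step 14
Reactants: 19 (4aR,5S,6S,8aR)-5,6-dihydroxy-3-(2-hydroxypropan-2-yl)-5,8a-dimethyl-4a,5,6,7,8,8a-hexahydronaphthalen-2(1H)-one; 20 angelic acid, (2Z)-2-methylbut-2-enoic acid
Product: 22 (4aR,5S,6S,8aR)-5-hydroxy-3-(2-hydroxypropan-2-yl)-5,8a-dimethyl-2-oxo-1,2,4a,5,6,7,8,8a-octahydronaphthalen-6-yl (2Z)-2-methylbut-2-enoate, via mixed anhydride 21 (not isolated)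
Conditions: 20 (3 equiv), 2,4,6-trichlorobenzoyl chloride, Et3N, toluene, rt; then 19, toluene, 80 °C
Reagents that add atoms: 2,4,6-trichlorobenzoyl chloride O=C(Cl)c1c(Cl)cc(Cl)cc1Cl (aroyl group of 21 only)
Why: Yamaguchi-type mixed anhydride esterification without a nucleophilic catalyst should acylate the only secondary hydroxyl (C3) and avoid the Z-to-E isomerisation of the angelate that acid chlorides or DMAP cause.

## Compound list

1 | 2-methyl-2-[(trimethylsilyl)oxy]but-3-yne | C#CC(C)(C)O[Si](C)(C)C | starting material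
2 | lithium 3-methyl-3-[(trimethylsilyl)oxy]but-1-yn-1-ide | [Li]C#CC(C)(C)O[Si](C)(C)C | intermediate
3 | 4-methyl-4-[(trimethylsilyl)oxy]pent-2-ynal | O=CC#CC(C)(C)O[Si](C)(C)C | intermediate
4 | 2-(triphenyl-λ5-phosphanylidene)propanal | CC(C=O)=P(c1ccccc1)(c1ccccc1)c1ccccc1 | starting material
5 | (2E)-2,6-dimethyl-6-[(trimethylsilyl)oxy]hept-2-en-4-ynal | O=C/C(C)=C/C#CC(C)(C)O[Si](C)(C)C | intermediate
6 | pent-1-en-3-one | CCC(=O)C=C | starting material
7 | (3Z)-3-{[tri(propan-2-yl)silyl]oxy}penta-1,3-diene | C/C=C(\O[Si](C(C)C)(C(C)C)C(C)C)C=C | intermediate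
8 | (1S,6R)-1,5-dimethyl-6-{3-methyl-3-[(trimethylsilyl)oxy]but-1-yn-1-yl}-4-{[tri(propan-2-yl)silyl]oxy}cyclohex-3-ene-1-carbaldehyde (C5 epimers) | CC(C)[Si](C(C)C)(C(C)C)OC1=CC[C@](C)(C=O)[C@@H](C#CC(C)(C)O[Si](C)(C)C)C1C | intermediate
9 | (1S,6R)-1,5-dimethyl-6-{3-methyl-3-[(trimethylsilyl)oxy]but-1-yn-1-yl}-4-oxocyclohex-2-ene-1-carbaldehyde (C5 epimers) | O=C1C=C[C@](C)(C=O)[C@@H](C#CC(C)(C)O[Si](C)(C)C)C1C | intermediate
10 | (4S,5S)-4-(2-methoxyethenyl)-4,6-dimethyl-5-{3-methyl-3-[(trimethylsilyl)oxy]but-1-yn-1-yl}cyclohex-2-en-1-one (E/Z, C6 epimers) | O=C1C=C[C@](C)(C=COC)[C@@H](C#CC(C)(C)O[Si](C)(C)C)C1C | intermediate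
11 | 2-[(1S,6S)-6-(3-hydroxy-3-methylbut-1-yn-1-yl)-1,5-dimethyl-4-oxocyclohex-2-en-1-yl]acetaldehyde (C5 epimers) | O=C1C=C[C@](C)(CC=O)[C@@H](C#CC(C)(C)O)C1C | intermediate
12 | 2-{(1S,6R)-6-[(1Z)-3-hydroxy-3-methyl-2-(tributylstannyl)but-1-en-1-yl]-1,5-dimethyl-4-oxocyclohex-2-en-1-yl}acetaldehyde | O=C1C=C[C@](C)(CC=O)[C@@H](/C=C(\[Sn](CCCC)(CCCC)CCCC)C(C)(C)O)C1C | intermediate
13 | 2-{(1S,6R)-6-[(1Z)-3-hydroxy-2-iodo-3-methylbut-1-en-1-yl]-1,5-dimethyl-4-oxocyclohex-2-en-1-yl}acetaldehyde | O=C1C=C[C@](C)(CC=O)[C@@H](/C=C(\I)C(C)(C)O)C1C | intermediate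
14 | (4aS,8aS)-6-hydroxy-7-(2-hydroxypropan-2-yl)-1,4a-dimethyl-4a,5,6,8a-tetrahydronaphthalen-2(1H)-one (C1 and C6 epimers) | O=C1C=C[C@]2(C)CC(O)C(C(C)(C)O)=C[C@H]2C1C | intermediate
15 | tripotassium C3,C4-dienolate C8,C11-dialkoxide of 14 (eudesmane numbering) | [K+].[K+].[K+].[O-]C1=C(C)[C@@H]2C=C(C(C)(C)[O-])C([O-])C[C@@]2(C)C=C1 | intermediate
16 | (1S,4aS,8aR)-1,6-dihydroxy-7-(2-hydroxypropan-2-yl)-1,4a-dimethyl-4a,5,6,8a-tetrahydronaphthalen-2(1H)-one (C6 epimers) | O=C1C=C[C@]2(C)CC(O)C(C(C)(C)O)=C[C@H]2[C@]1(C)O | intermediate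
17 | (1S,4aR,8aR)-1,6-dihydroxy-7-(2-hydroxypropan-2-yl)-1,4a-dimethyl-3,4,4a,5,6,8a-hexahydronaphthalen-2(1H)-one (C6 epimers) | O=C1CC[C@]2(C)CC(O)C(C(C)(C)O)=C[C@H]2[C@]1(C)O | intermediate
18 | (1S,2S,4aR,8aR)-7-(2-hydroxypropan-2-yl)-1,4a-dimethyl-1,2,3,4,4a,5,6,8a-octahydronaphthalene-1,2,6-triol (C6 epimers) | O[C@H]1CC[C@]2(C)CC(O)C(C(C)(C)O)=C[C@H]2[C@]1(C)O | intermediate
19 | (4aR,5S,6S,8aR)-5,6-dihydroxy-3-(2-hydroxypropan-2-yl)-5,8a-dimethyl-4a,5,6,7,8,8a-hexahydronaphthalen-2(1H)-one | O[C@H]1CC[C@]2(C)CC(=O)C(C(C)(C)O)=C[C@H]2[C@]1(C)O | intermediate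
20 | angelic acid, (2Z)-2-methylbut-2-enoic acid | C/C=C(/C)C(=O)O | starting material
21 | (2Z)-2-methylbut-2-enoic 2,4,6-trichlorobenzoic anhydride | C/C=C(/C)C(=O)OC(=O)c1c(Cl)cc(Cl)cc1Cl | intermediate
22 | (4aR,5S,6S,8aR)-5-hydroxy-3-(2-hydroxypropan-2-yl)-5,8a-dimethyl-2-oxo-1,2,4a,5,6,7,8,8a-octahydronaphthalen-6-yl (2Z)-2-methylbut-2-enoate | C/C=C(/C)C(=O)O[C@H]1CC[C@]2(C)CC(=O)C(C(C)(C)O)=C[C@H]2[C@]1(C)O | target

## Step count and risks

Total step count: 14. Longest linear sequence: 13 steps (steps 1, 2 and 4–14); step 3 is a one-step side branch.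

Steps most likely to fail:

**Step 4 (Diels–Alder).** The trisubstituted enynal may react sluggishly, the diene may be consumed by Lewis-acid-promoted aldol-type addition to the formyl group, or enantiofacial discrimination may be low. The fallback sets out from 5 and 7 and returns at 8. The cycloaddition is run without chiral catalyst (toluene, 110 °C, or Me2AlCl, CH2Cl2, −78 °C) to give racemic 8, that is 8 together with its enantiomer, the (1R,6S)-cyclohexenecarbaldehyde F1. Condensation with (1R,2R)-N,N'-dimethyl-1,2-diphenylethane-1,2-diamine (Et2O, molecular sieves) should give two diastereomeric imidazolidines, the aminal of 8 F2 and the aminal of the enantiomer F3, which are separated by chromatography. Mild hydrolysis of F2 (wet silica gel or aq. AcOH/THF) returns enantiopure 8.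

**Step 8 (hydrostannation–iodination).** The free aldehyde may be reduced or may disturb the hydroxyl-directed delivery of tin, and regiocontrol at the alkyne may erode. The fallback sets out from 10 and returns at 13. Treatment of 10 with pyridinium p-toluenesulfonate in MeOH should convert the methyl enol ether into the dimethyl acetal and cleave the silyl ether, giving the hydroxy alkynyl acetal F4. Trans-hydrostannation ([(C5Me5)RuCl]4, Bu3SnH, CH2Cl2) gives the alkenylstannane acetal F5, iododestannation (I2, 0 °C) gives the (Z)-iodo acetal F6, and aqueous acid (AcOH/THF/H2O) releases the aldehyde 13.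

**Step 9 (Nozaki–Hiyama–Kishi ring closure).** Protonation of the hindered alkenylchromium by the neighbouring hydroxyl, slow addition to the neopentyl-type aldehyde, or intermolecular coupling may outrun ring closure. The fallback sets out from 11 and returns at 14; it closes the same C7–C8 bond at the ketone oxidation level.
- Pinnick oxidation of 11 (NaClO2, NaH2PO4, 2-methylbut-2-ene) gives the carboxylic acid F7, and thioesterification (EtSH, EDC·HCl, DMAP) gives the S-ethyl thioester F8.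
- Trans-hydrostannation as in step 8 gives the alkenylstannane thioester F9.
- An intramolecular Liebeskind–Srogl-type coupling of thioester and stannane (Pd2(dba)3, tri(2-furyl)phosphine, monovalent copper diphenylphosphinate CuO2PPh2, THF, 50 °C) should give the bicyclic dienedione F10.
- Hydroxyl-directed reduction of the C8 ketone by the C11 hydroxyl (Me4NBH(OAc)3, AcOH/MeCN, −20 °C), which leaves the ring A enone untouched, returns 14.

Further compounds
F1 | step 4 | (1R,6S)-1,5-dimethyl-6-{3-methyl-3-[(trimethylsilyl)oxy]but-1-yn-1-yl}-4-{[tri(propan-2-yl)silyl]oxy}cyclohex-3-ene-1-carbaldehyde (enantiomer of 8) | CC(C)[Si](C(C)C)(C(C)C)OC1=CC[C@@](C)(C=O)[C@H](C#CC(C)(C)O[Si](C)(C)C)C1C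
F2 | step 4 | (4R,5R)-1,3-dimethyl-4,5-diphenylimidazolidine aminal of 8 | CN1[C@H](c2ccccc2)[C@@H](c2ccccc2)N(C)C1[C@@]1(C)CC=C(O[Si](C(C)C)(C(C)C)C(C)C)C(C)[C@@H]1C#CC(C)(C)O[Si](C)(C)C
F3 | step 4 | (4R,5R)-1,3-dimethyl-4,5-diphenylimidazolidine aminal of F1 | CN1[C@H](c2ccccc2)[C@@H](c2ccccc2)N(C)C1[C@]1(C)CC=C(O[Si](C(C)C)(C(C)C)C(C)C)C(C)[C@H]1C#CC(C)(C)O[Si](C)(C)C
F4 | step 8 | (4S,5S)-4-(2,2-dimethoxyethyl)-5-(3-hydroxy-3-methylbut-1-yn-1-yl)-4,6-dimethylcyclohex-2-en-1-one | O=C1C=C[C@](C)(CC(OC)OC)[C@@H](C#CC(C)(C)O)C1C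
F5 | step 8 | (4S,5R)-4-(2,2-dimethoxyethyl)-5-[(1Z)-3-hydroxy-3-methyl-2-(tributylstannyl)but-1-en-1-yl]-4,6-dimethylcyclohex-2-en-1-one | O=C1C=C[C@](C)(CC(OC)OC)[C@@H](/C=C(\[Sn](CCCC)(CCCC)CCCC)C(C)(C)O)C1C
F6 | step 8 | (4S,5R)-4-(2,2-dimethoxyethyl)-5-[(1Z)-3-hydroxy-2-iodo-3-methylbut-1-en-1-yl]-4,6-dimethylcyclohex-2-en-1-one | O=C1C=C[C@](C)(CC(OC)OC)[C@@H](/C=C(\I)C(C)(C)O)C1C
F7 | step 9 | 2-[(1S,6S)-6-(3-hydroxy-3-methylbut-1-yn-1-yl)-1,5-dimethyl-4-oxocyclohex-2-en-1-yl]acetic acid | O=C1C=C[C@](C)(CC(=O)O)[C@@H](C#CC(C)(C)O)C1C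
F8 | step 9 | S-ethyl 2-[(1S,6S)-6-(3-hydroxy-3-methylbut-1-yn-1-yl)-1,5-dimethyl-4-oxocyclohex-2-en-1-yl]ethanethioate | O=C1C=C[C@](C)(CC(=O)SCC)[C@@H](C#CC(C)(C)O)C1C
F9 | step 9 | S-ethyl 2-{(1S,6R)-6-[(1Z)-3-hydroxy-3-methyl-2-(tributylstannyl)but-1-en-1-yl]-1,5-dimethyl-4-oxocyclohex-2-en-1-yl}ethanethioate | O=C1C=C[C@](C)(CC(=O)SCC)[C@@H](/C=C(\[Sn](CCCC)(CCCC)CCCC)C(C)(C)O)C1C
F10 | step 9 | (4aS,8aS)-3-(2-hydroxypropan-2-yl)-5,8a-dimethyl-8a,5-dihydronaphthalene-2,6(1H,4aH)-dione (eudesma-1,6-diene-3,8-dione with 11-OH) | O=C1C=C[C@]2(C)CC(=O)C(C(C)(C)O)=C[C@H]2C1C
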